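Readings and results stem from a simulated flask from invented constants; scatter was added.

The difference [Ptn] − [Sbt] cannot change in a closed flask, since each Pdt formed takes one Sbt and one Ptn. The beta and gamma runs both hold 0.250 M, so the gamma run is charged like the beta run at a later stage, but with its clock reset. The decision is whether the epsilon charge and its single reading at 9.7 min are worth running, and whether early rates can be taken as the steady law.

| flask | Sbt | Ptn | Ctl | Pdt | time |
|---|---|---|---|---|---|
| beta | 0.500 M | 0.750 M | 0.0500 M |  |  |
| gamma | 0.300 M | 0.550 M | 0.0500 M |  |  |
| delta | 0.500 M | 0.380 M | 0.0500 M |  |  |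
| eta | 0.500 M | 0.750 M | 0.0500 M | 0.250 M |  |
| epsilon | 0.500 M | 0.120 M | 0.0500 M |  | 9.7 min |

- beta run (time / min: [Pdt] / M): 0.39: 0.012; 0.87: 0; 1.9: 0.021; 4.3: 0.093; 9.7: 0.275
- gamma run (time / min: [Pdt] / M): 0.39: 0; 0.87: 0.019; 1.9: 0.009; 4.3: 0.073; 9.7: 0.163
- delta run (time / min: [Pdt] / M): 0.39: 0.004; 0.87: 0.003; 1.9: 0.020; 4.3: 0.060; 9.7: 0.179
- eta run (time / min: [Pdt] / M): 0.39: 0.245; 0.87: 0.249; 1.9: 0.280; 4.3: 0.351; 9.7: 0.513

(each reading ± 0.007 M)

1. the power of [Ptn] that the first rate follows, about the charge of the beta run; measure it at two percent of Sbt made into Pdt
2. the power of [Sbt] that the first rate follows, about the charge of the beta run; measure it at two percent of Sbt made into Pdt (one fixed amount of Pdt, the same in the runs compared)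
3. the gamma run starts with 0.200 M less of Sbt and of Ptn than the beta run, and with no Pdt. Compared where both hold the same amount of Sbt, once fifteen percent of what the gamma run was charged with has turned into Pdt, is the gamma run faster, slower or alike (within a tenth)?
4. Pdt in the epsilon run at 9.7 min, as a share of the Sbt charged

- Overall: Sbt + Ptn -> Pdt, with Ctl as catalyst.
- Constant volume, constant temperature.
- Bound and free are read together.
- An order is taken over about fifteen percent of the charge, up and down.

The beta run climbs in a straight late stretch, and that slope, carried back to zero Pdt, cuts the time axis late: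

v = 0.0337 M min⁻¹
lag = 4.3 min − 0.093 M/v = 1.54 min

This intercept is the lag, the delay of a ramp behind its start. The eta run, charged with Pdt, gains 0.263 M by 9.7 min, close to the 0.275 M of the beta run, so added Pdt does not set the delay. My reckoning treats the start as a first-order step response with the lag as its time constant, so the fraction of the start still to come is exp(−t/lag).

The delta run has a slope of 0.0220 M min⁻¹, which gives a steady order in Ptn of 0.625. The beta run passes two percent before its 1.9 min reading, inside the ramp, where rate grows with time and Pdt with time squared. Rate at fixed Pdt therefore follows the square root of the steady rate, and ord_R comes to 0.312. The same factor of 0.5 applies to ord_S, though the gamma run changes both charges and gives no clean steady value.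

The gamma run reaches the asked point between its readings at 1.9 min and 4.3 min, so I take the midpoint:

fraction left = exp(−3.10 min/lag) = 13.4%

The beta run has used up 0.200 M at about 7.47 min, when the fraction left is 0.782%, and it reaches the matched Sbt a little later still. The ratio of the two started fractions, gamma over beta, is then about 0.873, which makes the gamma run slower, narrowly.

In the epsilon run Ptn is the limiting reagent, with 0.120 M against 0.500 M of Sbt, so the flask is pseudo-first-order in Ptn. The delta slope over its mean Ptn in that stretch gives:

k′ = 0.0846 min⁻¹
Ptn left = exp(−k′(9.7 min − lag)) = 50.1%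
Pdt = 12.0% of the Sbt charged

An order below one raises k′ as Ptn falls, so this figure sits low, but the reading is worth taking and the charge stands.

The forecast gives 0.45, 0.35, alike and 12.5%, differing from this reckoning on the first and third, with the words “At matched Sbt, gamma is about 90% activated, so it is borderline alike.”

The flask gives 0.25, 0.20, slower and 14.1%.

    Q + Sbt ⇌ Ctl.Sbt, settled at all times (0.5540 M⁻¹)
    Ctl.Sbt + Ptn ⇌ Ctl.Sbt.Ptn, settled at all times (9.340 M⁻¹)
    Ctl.Sbt.Ptn → Pdt + Q (1.602 min⁻¹)
    Ctl → Q (0.4020 min⁻¹)

At matched Sbt the gamma run goes at 0.77 of the beta rate, against the 0.873 that the lag of 1.54 min gave. It falls below the 1.0 of the same flask with a quick path from Ctl to Q, and the slowness of that path is the reason. Carried to the eta run, which shares the beta charge of Sbt and Ptn, the lag plus beta's slope puts Pdt made at a quarter of the Sbt charged at 5.25 min, and the eta run stands there at 5.07 min.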